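We decide to read the flask on the clock of the east run, since the two share their equivalents and differ in starting concentration.

| flask | starting material | partner | second reagent | remark | time |
|---|---|---|---|---|---|
| south-east | 0.10 M | 0.90 equiv | 1.2 equiv | the very flask that is asked about, followed so far |  |
| east | 0.067 M | 0.90 equiv | 1.2 equiv | run made earlier |  |
| flask | 0.10 M | 0.900 equiv | 1.20 equiv |  | 4.0 h |

- south-east (time / min: target / %): 8.00: 1.0; 15.0: 1.2; 25.0: 0.7; 30.0: 1.7; 40.0: 2.4; 50.0: 3.4
- east (time / h: target / %): 0.667: 1.6; 1.33: 3.9; 2.00: 7.2; 2.50: 8.7; 3.00: 12.4; 4.00: 16.1

(scatter of a reading: 0.5 percentage points)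

- amount of target in percent of the starting material charged, at 25 min, 80 min, 2.5 h and 4.0 h

If each step joins two species, then at fixed equivalents a percentage depends on concentration times time. One hour in the flask then counts as 1.49 east hours; this clock factor, the starting concentration of the flask over that of the east run, is our tool. We test it on the south-east run, the flask followed so far, and its reading of 3.4% at 50.0 min. That time maps to 1.24 h on the east clock, where the east readings interpolate to 3.60%, within the scatter.

Now we draw the curve. In the flask the opening slope, from the first east reading, is 0.0358 h⁻¹ as a fraction of the charge. The east readings from 1.33 h to 4.00 h climb at 0.0457 h⁻¹, so the later straight stretch of the flask, at 0.0681 h⁻¹, is steeper than the opening slope. Run back to zero, that line puts the knee of this induction period at: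

flask time = 0.319 h

At 25 min, the scaled first east reading gives 1.49% and the flask's own reading is 0.7%, so we take their mean, 1.10%.

At 80 min, the east clock shows 1.99 h, beside the east reading of 7.2% at 2.00 h, which we take.

At 2.5 h, the east clock shows 3.73 h. The east slope of the last hour, 0.0370 h⁻¹, gives 15.1%.

At 4.0 h, the east clock shows 5.96 h, beyond the readings. The straight stretch gives 25.1%. Going round again with the last-hour slope gives 23.4%. We commit to the mean, 24.2%.

The forecast, holding that “percent conversion seems to depend on concentration × time”, gives 1.4%, 6.8%, 15% and 25%.

The flask gives 1.14%, 6.85%, 14.8% and 23.7%.

    starting material + second reagent → side product (k = 0.0250 M⁻¹ min⁻¹)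
    second reagent + intermediate → target (k = 0.0260 M⁻¹ min⁻¹)
    starting material + partner → intermediate (k = 0.180 M⁻¹ min⁻¹)

Each step in this scheme takes two reactants, the form the clock factor assumed, and at 4.00 h the flask holds 44.7% intermediate beside 23.7% target. We use the factor once more on the east run: its reading of 16.1% at 4.00 h belongs to flask time 2.68 h, where the flask, interpolated between its last two values, stands at 15.9%.

The runs are simulated from invented constants; scatter was added.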